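all flasks: free catalyst 0.10 mM
- elm: starting material 0.20 M; coupling partner 0.090 M; scavenger 0.15 M; run made earlier
- flask: starting material 0.10 M; coupling partner 0.0900 M; scavenger 0.150 M; time 10 d

elm run (percent of the starting material charged)

| time / d | starting material / % | target / % |
|---|---|---|
| 0.417 | 87.1 | 12.3 |
| 0.833 | 75.4 | 22.2 |
| 1.25 | 68.3 | 28.6 |
| 1.67 | 61.1 | 33.4 |
| 2.00 | 58.2 | 35.6 |
| 2.50 | 54.9 | 37.5 |
| 3.00 | 51.6 | 37.8 |

(scatter of a reading: 0.5 percentage points)

- the earlier runs do not show how much of coupling partner is bound; that part of a forecast is a guess

* part of the starting material that has reacted at 10 d
* share of the unused coupling partner that is free and not bound as idle adduct, at 10 d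

Start from late times, where a flask shows what its charge can pay for. Read the last line of the elm run: at 3.00 d the starting material used comes to 0.0968 M, which passes the 0.090 M of coupling partner charged. So something beyond the coupling consumes starting material, but take the coupling first. Assume one partner for each target, and hold two amounts against each other: partner charged and starting material charged. In the new flask their ratio is 90.0 %, the coupling share: the part of the starting material that the partner can turn into target. The partner is the limiting reagent here, with 0.0900 M against 0.10 M.

Now check the time. The new flask holds half the starting material of the elm run, so if it runs at half pace, the 3.00 d of the elm run stretch to 6.00 d, shorter than 10 d. My reckoning is therefore the share, plus an excess I do not size.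

The forecast stands above that share, with 94 % reacted (85 % to 99 %). It puts 75 % of the unused partner free (35 % to 97 %), saying “most is free once starting material is low”.

The new flask gives 95.3 % reacted and >99.9 % free at 10 d. Side product stands there at 10.6 %, each one counted as two. Subtract the coupling share: 5.3 percentage points reacted beyond it, near half that side product.

    starting material + catalyst intermediate A → catalyst intermediate B (k = 0.120 M⁻¹ s⁻¹)
    coupling partner + released group ⇌ idle adduct, settled at all times (K = 25.0 M⁻¹)
    catalyst intermediate B ⇌ released group + catalyst intermediate C (K = 0.0450 M, k = 0.320 s⁻¹)
    starting material + target → side product (k = 6.10 × 10⁻⁶ M⁻¹ s⁻¹)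
    catalyst intermediate C → free catalyst + target (k = 0.120 s⁻¹)
    scavenger + released group → scavenged by-product (k = 4.40 × 10⁻⁴ M⁻¹ s⁻¹)
    coupling partner + free catalyst → catalyst intermediate A (k = 0.190 M⁻¹ s⁻¹)

Try a neighbour flask, the same but with 0.054 M of partner: the share gives 54.0 %. That flask reacts 64.0 % at 10 d, so 10 points lie beyond the share, beside 19.9 % of side product.

Readings and results stem from a simulated flask on assumed constants, noise included.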